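**Retrosynthetic overview**
- Target 11 is the cyclic hemiketal of an α‑bromo δ‑hydroxy ketone. The last step is C3 bromination of hydroxy ketone 9, after which the oxane ring closes by itself (formed last).
- The (E)‑CH=CHBr group comes from a masked aldehyde (lactol 6) by bromo‑olefination. Lactol 6 comes from α‑chloro‑γ‑lactone 5, a temporary ring that carries both carbon stereocentres.
- Key disconnection is C4–C5 (oxane numbering): a homoenolate of butan‑2‑one (Grignard reagent of bromo ketal 2) is joined to the β‑carbon of butenolide 1. The resulting enolate is chlorinated in the same flask, which creates the tertiary C–Cl centre.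
- Ring order: the butenolide ring is present from 1, is opened in step 3, and the oxane hemiketal forms in step 5.

Assumption: which Josiphos antipode gives (4R) in 5 cannot be predicted with certainty and is fixed by one analytical run (both antipodes are commercial); it is written as (R,S_p) below.

**Step 1**
Reactants: 1 3‑methylfuran‑2(5H)‑one; 2 2‑(2‑bromoethyl)‑2‑methyl‑1,3‑dioxolane
Product: 5 (3S,4R)‑3‑chloro‑3‑methyl‑4‑[2‑(2‑methyl‑1,3‑dioxolan‑2‑yl)ethyl]oxolan‑2‑one, via Grignard reagent 3 (not isolated), via magnesium enolate 4 (not isolated)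
Conditions: 2 (1.4 equiv), Mg, 2‑MeTHF, 25 °C; then 1, CuBr·SMe2 (5 mol %), (R,S_p)‑Josiphos (6 mol %), t‑BuOMe, −78 → −40 °C; then NCS (1.6 equiv), THF, −78 → −20 °C
Reagents that add atoms: N‑chlorosuccinimide (ClN1C(=O)CCC1=O)
Why: Proposed new method: Grignard reagent 3 is a homoenolate (d3) equivalent of butan‑2‑one, and its Cu(I)/diphosphine‑catalysed 1,4‑addition (π‑complex, Cu(III) σ‑adduct at the β‑carbon, reductive elimination) joins its carbon to the electrophilic β‑carbon of 1 with C4 set by the ligand, after which the ring‑bound enolate 4 is chlorinated by NCS on the face anti to the new C4 chain (Cl trans to the chain, 3S); the closest known reaction types are the Cu/ferrocenyl‑diphosphine‑catalysed asymmetric conjugate addition of Grignard reagents to unsaturated lactones and esters, and conjugate addition–enolate trapping on 2‑methylcycloalkenones that builds adjacent tertiary and quaternary centres.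

**Step 2**
Reactants: 5 (3S,4R)‑3‑chloro‑3‑methyl‑4‑[2‑(2‑methyl‑1,3‑dioxolan‑2‑yl)ethyl]oxolan‑2‑one
Product: 6 (3S,4R)‑3‑chloro‑3‑methyl‑4‑[2‑(2‑methyl‑1,3‑dioxolan‑2‑yl)ethyl]oxolan‑2‑ol (anomer mixture)
Conditions: DIBAL‑H (1.15 equiv), CH2Cl2, −78 °C; Rochelle salt work‑up
Reagents that add atoms: none
Why: Low‑temperature DIBAL‑H reduction of a γ‑lactone stops at the aluminium hemiacetal and gives the lactol on work‑up; the ketal, the tertiary chloride and both stereocentres (C3 is quaternary) are untouched.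

**Step 3**
Reactants: 6 (3S,4R)‑3‑chloro‑3‑methyl‑4‑[2‑(2‑methyl‑1,3‑dioxolan‑2‑yl)ethyl]oxolan‑2‑ol
Product: 8 (2R,3S,4E)‑5‑bromo‑3‑chloro‑3‑methyl‑2‑[2‑(2‑methyl‑1,3‑dioxolan‑2‑yl)ethyl]pent‑4‑en‑1‑ol, via hydroxy aldehyde 7 (not isolated)
Conditions: CrBr2 (6 equiv), CHBr3 (2 equiv), THF, 0 → 23 °C, dark
Reagents that add atoms: bromoform (BrC(Br)Br)
Why: Takai olefination, in which the small equilibrium share of ring‑opened aldehyde 7 is trapped by the gem‑dichromium species from CHBr3/CrBr2 and anti elimination gives the (E)‑bromoalkene (the α‑quaternary centre reinforces E; CrBr2 instead of CrCl2 avoids Br/Cl scrambling); no stereocentre is touched.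

**Step 4**
Reactants: 8 (2R,3S,4E)‑5‑bromo‑3‑chloro‑3‑methyl‑2‑[2‑(2‑methyl‑1,3‑dioxolan‑2‑yl)ethyl]pent‑4‑en‑1‑ol
Product: 9 (5R,6S,7E)‑8‑bromo‑6‑chloro‑5‑(hydroxymethyl)‑6‑methyloct‑7‑en‑2‑one (drawn and named as the open‑chain hydroxy ketone)
Conditions: 1 M aq. HCl/THF (1:5), 0 → 23 °C, stopped at full conversion
Reagents that add atoms: water (O)
Why: Acid‑catalysed ketal hydrolysis through the oxocarbenium ion, run in a water‑poor medium of low ionising power so that the tertiary allylic chloride does not solvolyse; the stereocentres are not involved.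

**Step 5**
Reactants: 9 (5R,6S,7E)‑8‑bromo‑6‑chloro‑5‑(hydroxymethyl)‑6‑methyloct‑7‑en‑2‑one
Product: 11 (2R,3S,5R)‑3‑bromo‑5‑[(2S,3E)‑4‑bromo‑2‑chlorobut‑3‑en‑2‑yl]‑2‑methyloxan‑2‑ol, via open‑chain bromo ketone 10 (not isolated)
Conditions: NBS (1.05 equiv), TsOH·H2O (10 mol %), CH2Cl2, 0 → 23 °C, dark; then Bu4NBr (0.2 equiv), 23 °C
Reagents that add atoms: N‑bromosuccinimide (BrN1C(=O)CCC1=O); tetrabutylammonium bromide (CCCC[N+](CCCC)(CCCC)CCCC.[Br-], degenerate bromide exchange at C3 only)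
Why: Acid‑catalysed α‑bromination of the methyl ketone through its more substituted enol puts Br on C3 and not on CH3, bromo ketone 10 closes to the six‑membered hemiketal, and C3 and C2 are set under thermodynamic control (bromide exchange on the open form, ring–chain tautomerism) in favour of the isomer with Br, CH3 and the C5 side chain equatorial and the anomeric OH axial, which is (2R,3S,5R).

**Compound list**
1 | 3‑methylfuran‑2(5H)‑one | CC1=CCOC1=O | starting material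
2 | 2‑(2‑bromoethyl)‑2‑methyl‑1,3‑dioxolane | CC1(CCBr)OCCO1 | starting material
3 | [2‑(2‑methyl‑1,3‑dioxolan‑2‑yl)ethyl]magnesium bromide | CC1(CC[Mg]Br)OCCO1 | intermediate
4 | bromomagnesium (4S)‑3‑methyl‑4‑[2‑(2‑methyl‑1,3‑dioxolan‑2‑yl)ethyl]‑4,5‑dihydrofuran‑2‑olate (same spatial arrangement at C4 as in 5; the descriptor changes by CIP priority only) | CC1=C(O[Mg]Br)OC[C@H]1CCC2(C)OCCO2 | intermediate
5 | (3S,4R)‑3‑chloro‑3‑methyl‑4‑[2‑(2‑methyl‑1,3‑dioxolan‑2‑yl)ethyl]oxolan‑2‑one (Cl trans to the C4 chain) | C[C@@]1(Cl)C(=O)OC[C@H]1CCC2(C)OCCO2 | intermediate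
6 | (3S,4R)‑3‑chloro‑3‑methyl‑4‑[2‑(2‑methyl‑1,3‑dioxolan‑2‑yl)ethyl]oxolan‑2‑ol, anomer mixture | C[C@@]1(Cl)C(O)OC[C@H]1CCC2(C)OCCO2 | intermediate
7 | (2S,3R)‑2‑chloro‑3‑(hydroxymethyl)‑2‑methyl‑5‑(2‑methyl‑1,3‑dioxolan‑2‑yl)pentanal | C[C@@](Cl)(C=O)[C@@H](CO)CCC1(C)OCCO1 | intermediate
8 | (2R,3S,4E)‑5‑bromo‑3‑chloro‑3‑methyl‑2‑[2‑(2‑methyl‑1,3‑dioxolan‑2‑yl)ethyl]pent‑4‑en‑1‑ol | C[C@@](Cl)(/C=C/Br)[C@@H](CO)CCC1(C)OCCO1 | intermediate
9 | (5R,6S,7E)‑8‑bromo‑6‑chloro‑5‑(hydroxymethyl)‑6‑methyloct‑7‑en‑2‑one | C[C@@](Cl)(/C=C/Br)[C@@H](CO)CCC(C)=O | intermediate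
10 | (3S,5R,6S,7E)‑3,8‑dibromo‑6‑chloro‑5‑(hydroxymethyl)‑6‑methyloct‑7‑en‑2‑one | C[C@@](Cl)(/C=C/Br)[C@@H](CO)C[C@H](Br)C(C)=O | intermediate
11 | (2R,3S,5R)‑3‑bromo‑5‑[(2S,3E)‑4‑bromo‑2‑chlorobut‑3‑en‑2‑yl]‑2‑methyloxan‑2‑ol | C[C@@](Cl)(/C=C/Br)[C@H]1CO[C@@](C)(O)[C@@H](Br)C1 | target

**Totals**
Total step count: 5 (the Grignard reagent is made and used within step 1). Longest linear sequence: 5 steps.

**Steps most likely to fail, with fallbacks**

Step 1 is the riskiest. The α‑methylated butenolide is a sluggish acceptor, 1,2‑addition can compete, and the enantioselectivity is unproven. The fallback replaces catalyst control by auxiliary control and builds the quaternary centre stepwise; it sets out from 2 (as its Grignard reagent 3) and comes back at 5. Reagent 3 is added (CuBr·SMe2 10 mol %, THF, −78 °C) to (5S)‑5‑[(1S,2R,5S)‑menthyloxy]furan‑2(5H)‑one (C[C@H]1CC[C@@H]([C@H](C1)O[C@H]2OC(=O)C=C2)C(C)C, from (+)‑menthol). Attack anti to the menthyloxy group gives (4S,5S)‑5‑[(1S,2R,5S)‑menthyloxy]‑4‑[2‑(2‑methyl‑1,3‑dioxolan‑2‑yl)ethyl]oxolan‑2‑one F1. NaBH4 in aqueous KOH followed by careful acidification to pH 3–4 releases menthol and closes (4S)‑4‑[2‑(2‑methyl‑1,3‑dioxolan‑2‑yl)ethyl]oxolan‑2‑one F2. LDA/MeI (THF, −78 °C) gives the trans lactone (3S,4S)‑3‑methyl‑4‑[2‑(2‑methyl‑1,3‑dioxolan‑2‑yl)ethyl]oxolan‑2‑one F3. LDA then NCS (−78 °C) chlorinates anti to the C4 chain and gives 5.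

Step 3 may fail because the lactol releases little free aldehyde and because Cr(II) could reduce the C–Cl bond of the α‑chloro aldehyde. The fallback avoids chromium; it sets out from 6 and comes back at 8. Colvin homologation (TMSCHN2/LDA, 2.2 equiv, THF, −78 → 0 °C) turns the lactol into (2R,3S)‑3‑chloro‑3‑methyl‑2‑[2‑(2‑methyl‑1,3‑dioxolan‑2‑yl)ethyl]pent‑4‑yn‑1‑ol F4. Hydrozirconation with Cp2Zr(H)Cl (2.2 equiv, THF, 23 °C; syn addition, Zr on the terminal carbon) and bromination of the alkenylzirconium with NBS (0 °C, retention) give the (E)‑bromoalkene 8.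

Step 5 carries two risks: bromination at CH3 instead of C3, and an unfavourable C3 epimer ratio. The fallback fixes the regiochemistry structurally; it sets out from 9 and comes back at 11. Cyclodehydration (PPTS, 4 Å MS, benzene, 60 °C) gives the endocyclic enol ether (3R)‑3‑[(2S,3E)‑4‑bromo‑2‑chlorobut‑3‑en‑2‑yl]‑6‑methyl‑3,4‑dihydro‑2H‑pyran F5, in which only the ring enol‑ether carbon can take up bromine. NBS in THF/H2O (0 °C) adds Br there and water at the oxocarbenium carbon, and Bu4NBr in the same flask equilibrates C3 to give 11. A minor C3 epimer is separable and can be re‑equilibrated.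

**Further compounds**
F1 | step 1 | (4S,5S)‑5‑{[(1S,2R,5S)‑5‑methyl‑2‑(propan‑2‑yl)cyclohexyl]oxy}‑4‑[2‑(2‑methyl‑1,3‑dioxolan‑2‑yl)ethyl]oxolan‑2‑one | C[C@H]1CC[C@@H]([C@H](C1)O[C@H]2OC(=O)C[C@@H]2CCC3(C)OCCO3)C(C)C
F2 | step 1 | (4S)‑4‑[2‑(2‑methyl‑1,3‑dioxolan‑2‑yl)ethyl]oxolan‑2‑one | O=C1C[C@H](CCC2(C)OCCO2)CO1
F3 | step 1 | (3S,4S)‑3‑methyl‑4‑[2‑(2‑methyl‑1,3‑dioxolan‑2‑yl)ethyl]oxolan‑2‑one | C[C@@H]1C(=O)OC[C@H]1CCC2(C)OCCO2
F4 | step 3 | (2R,3S)‑3‑chloro‑3‑methyl‑2‑[2‑(2‑methyl‑1,3‑dioxolan‑2‑yl)ethyl]pent‑4‑yn‑1‑ol | C[C@@](Cl)(C#C)[C@@H](CO)CCC1(C)OCCO1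
F5 | step 5 | (3R)‑3‑[(2S,3E)‑4‑bromo‑2‑chlorobut‑3‑en‑2‑yl]‑6‑methyl‑3,4‑dihydro‑2H‑pyran | C[C@@](Cl)(/C=C/Br)[C@H]1COC(C)=CC1
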